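**Retrosynthetic overview**

1. The target is traced back to a dauc-8-ene-4β,6α,10α-triol: the 8α,9α-diol comes from a late cis-dihydroxylation of C8=C9, and the two esters from angelic acid.
2. The triol comes from a bicyclic hydroxy dienone by isopropyl addition to the C4 ketone and formal hydration of the C5=C6 enone.
3. Key disconnection: alkyne + ethylene + CO close the cyclopentenone, and in the same pot the resulting cis-dialkenylcyclopropane rearranges to the cycloheptadiene. This forms C1–C10 and sets the quaternary C1 and C10.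
4. The cascade precursor is a cis-1-propynyl-2-[(E)-borylvinyl]cyclopropane, made by enantioselective cyclopropanation of a (Z)-enynol from propargyl alcohol and propyne.
5. Ring order: cyclopropane (step 3, sacrificial), then the five-membered ring and the seven-membered ring, both in step 6.

Assumption: positions use daucane numbering (C1 = ring-fusion carbon with the angular methyl, C4 = carbinol carbon with the isopropyl group, C5 = ring-fusion CH, C6–C10 = the other seven-ring carbons, methyl on C8). α is the face opposite the angular methyl. The dioxaborolane-controlled cyclopropanation is assumed to show the facial preference known for simple allylic alcohols, which is why the (4S,5S) ligand is used.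

**Step 1**
Reactants: 1 prop-2-yn-1-ol
Product: 2 (Z)-3-iodo-2-methylprop-2-en-1-ol
Conditions: MeMgBr (2.5 equiv), CuI (10 mol%), THF, −10 °C → rt; then I2, −10 °C
Reagents that add atoms: methylmagnesium bromide (C[Mg]Br), iodine (II)
Why: Copper-catalysed carbomagnesiation of the propargylic magnesium alkoxide is anti (chelated alkenylmagnesium), so iodinolysis with retention gives only the Z iodide, which fixes the later cis relationship on the cyclopropane.

**Step 2**
Reactants: 2 (Z)-3-iodo-2-methylprop-2-en-1-ol, 3 propyne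
Product: 4 (Z)-2-methylhex-2-en-4-yn-1-ol
Conditions: 3 (excess), Pd(PPh3)2Cl2 (2 mol%), CuI (4 mol%), Et3N, THF, 0 °C → rt
Reagents that add atoms: none
Why: Sonogashira coupling of the alkenyl iodide proceeds with retention of the Z geometry and tolerates the free hydroxyl.

**Step 3**
Reactants: 4 (Z)-2-methylhex-2-en-4-yn-1-ol
Product: 5 [(1R,2R)-1-methyl-2-(prop-1-yn-1-yl)cyclopropyl]methanol
Conditions: Et2Zn (2.2 equiv), CH2I2 (4.4 equiv), DME, CH2Cl2, −10 °C; then 4 and (4S,5S)-2-butyl-N,N,N′,N′-tetramethyl-1,3,2-dioxaborolane-4,5-dicarboxamide (1.2 equiv, recovered), 0 °C → rt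
Reagents that add atoms: diiodomethane (ICI)
Why: Charette asymmetric Simmons–Smith cyclopropanation, in which the zinc alkoxide bound to the chiral dioxaborolane directs CH2 transfer to one face of the allylic alkene (ligand control, giving 1R,2R) and the concerted syn addition keeps CH2OH and propynyl cis.

**Step 4**
Reactants: 5 [(1R,2R)-1-methyl-2-(prop-1-yn-1-yl)cyclopropyl]methanol
Product: 6 (1R,2R)-1-methyl-2-(prop-1-yn-1-yl)cyclopropane-1-carbaldehyde
Conditions: nPr4N[RuO4] (5 mol%), NMO (1.5 equiv), 4 Å MS, CH2Cl2, rt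
Reagents that add atoms: none
Why: Ley–Griffith oxidation stops at the aldehyde, which has no α-hydrogen and cannot epimerise.

**Step 5**
Reactants: 6 (1R,2R)-1-methyl-2-(prop-1-yn-1-yl)cyclopropane-1-carbaldehyde
Product: 7 4,4,5,5-tetramethyl-2-[(E)-2-[(1S,2S)-1-methyl-2-(prop-1-yn-1-yl)cyclopropyl]ethenyl]-1,3,2-dioxaborolane
Conditions: CH2(Bpin)2 (1.2 equiv), lithium 2,2,6,6-tetramethylpiperidide (1.2 equiv), THF, 0 °C; then 6, −78 °C → rt
Reagents that add atoms: bis(4,4,5,5-tetramethyl-1,3,2-dioxaborolan-2-yl)methane (CC1(C)OB(CB2OC(C)(C)C(C)(C)O2)OC1(C)C)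
Why: Boron–Wittig olefination, in which the lithiated geminal bis(boronate) adds to the aldehyde and syn B–O elimination gives the trans alkenylboronate, the geometry that later puts boron on the outer position of the rearranging terminus.

**Step 6**
Reactants: 7 4,4,5,5-tetramethyl-2-[(E)-2-[(1S,2S)-1-methyl-2-(prop-1-yn-1-yl)cyclopropyl]ethenyl]-1,3,2-dioxaborolane, 8 ethene, 9 carbon monoxide
Product: 12 (3aR,4S)-4-hydroxy-3a,6-dimethyl-3,3a,4,7-tetrahydroazulen-1(2H)-one, via cis-dialkenylcyclopropane enone 10 (not isolated), via bicyclic allylboronate 11 (not isolated)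
Conditions: Co2(CO)8 (20 mol%), 9 (10 bar), 8 (30 bar), toluene, 110 °C, 16 h; vent, 150 °C, 6 h; then NaBO3·4H2O, THF–H2O, rt
Reagents that add atoms: sodium perborate tetrahydrate ([Na+].[O-]OB=O)
Why: Proposed new method: a cobalt-mediated Pauson–Khand [2+2+1] of the internal alkyne with ethene and CO (closest known case: 2-alkyl-3-methylcyclopent-2-enones such as dihydrojasmone from alk-2-ynes and ethene, the bulkier cyclopropyl group ending next to the carbonyl) creates the second alkenyl group of a cis-1,2-dialkenylcyclopropane, which on further heating undergoes the divinylcyclopropane–cycloheptadiene (Cope) rearrangement through the boat transition state (closest known case: the angular-methyl hydroazulene annulations of 1-(2-vinylcyclopropyl)-2-methylcycloalkenes), so the five- and seven-membered rings close in one operation and the cyclopropane configuration is transferred to C1 and C10 (methyl on the inner, boron on the outer terminus position, hence trans), after which the allylic C–B bond is oxidised with retention.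

**Step 7**
Reactants: 12 (3aR,4S)-4-hydroxy-3a,6-dimethyl-3,3a,4,7-tetrahydroazulen-1(2H)-one
Product: 14 (3aR,4S,8R,8aR)-4,8-dihydroxy-3a,6-dimethyl-3,3a,4,7,8,8a-hexahydroazulen-1(2H)-one, via β-boryl ketone 13 (not isolated)
Conditions: B2pin2 (1.2 equiv), CuCl (5 mol%), DPEphos (5 mol%), NaOtBu (10 mol%), MeOH (2 equiv), THF, rt; then NaBO3·4H2O, THF–H2O, 0 °C
Reagents that add atoms: bis(pinacolato)diboron (CC1(C)OB(B2OC(C)(C)C(C)(C)O2)OC1(C)C; its boron stays only in 13), sodium perborate tetrahydrate ([Na+].[O-]OB=O)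
Why: Copper-catalysed conjugate borylation of the s-cis enone followed by stereoretentive C–B oxidation is a formal anti-Markovnikov hydration, in which Cu–Bpin should add to C6 from the face opposite the angular methyl on the neighbouring ring-fusion carbon and the C5 proton ends up α (trans-fused ketone) by protonation from the same face and base equilibration next to the carbonyl.

**Step 8**
Reactants: 14 (3aR,4S,8R,8aR)-4,8-dihydroxy-3a,6-dimethyl-3,3a,4,7,8,8a-hexahydroazulen-1(2H)-one
Product: 15 (1S,3aR,4S,8R,8aR)-3a,6-dimethyl-1-(propan-2-yl)-1,2,3,3a,4,7,8,8a-octahydroazulene-1,4,8-triol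
Conditions: CeCl3 (5 equiv, dried), iPrMgCl (5 equiv), THF, −78 °C, 1 h; then 14, −78 → −20 °C; aq. NH4Cl
Reagents that add atoms: isopropylmagnesium chloride (CC(C)[Mg]Cl)
Why: Organocerium 1,2-addition (Imamoto conditions) tolerates the free hydroxyls as cerium alkoxides and suppresses enolisation, and iPrCeCl2 attacks the cyclopentanone from the α face, away from the C6 substituent on the adjacent carbon and the 1,3-related angular methyl, giving the 4β-hydroxy-4α-isopropyl centre.

**Step 9**
Reactants: 15 (1S,3aR,4S,8R,8aR)-3a,6-dimethyl-1-(propan-2-yl)-1,2,3,3a,4,7,8,8a-octahydroazulene-1,4,8-triol, 16 (Z)-2-methylbut-2-enoic acid (angelic acid)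
Product: 17 (1S,3aR,4S,8R,8aR)-1-hydroxy-3a,6-dimethyl-1-(propan-2-yl)-1,2,3,3a,4,7,8,8a-octahydroazulene-4,8-diyl bis[(Z)-2-methylbut-2-enoate]
Conditions: 16 (3 equiv), 2,4,6-trichlorobenzoyl chloride (3 equiv), Et3N (6 equiv), toluene, rt, 2 h; then 15, 80 °C, 12 h
Reagents that add atoms: none
Why: Yamaguchi-type mixed-anhydride esterification run without a nucleophilic catalyst acylates both secondary hydroxyls without Z-to-E isomerisation of the angeloyl groups, the tertiary hydroxyl does not react, and no stereocentre is touched.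

**Step 10**
Reactants: 17 (1S,3aR,4S,8R,8aR)-1-hydroxy-3a,6-dimethyl-1-(propan-2-yl)-1,2,3,3a,4,7,8,8a-octahydroazulene-4,8-diyl bis[(Z)-2-methylbut-2-enoate]
Product: 18 (1S,3aR,4R,5R,6S,8R,8aR)-1,5,6-trihydroxy-3a,6-dimethyl-1-(propan-2-yl)decahydroazulene-4,8-diyl bis[(Z)-2-methylbut-2-enoate] (6α,10α-diangeloyloxy-4β,8α,9α-trihydroxydaucane, CNP0194216.1)
Conditions: OsO4 (5 mol%), NMO (1.3 equiv), acetone–H2O 5:1, 0 °C → rt; aq. Na2SO3
Reagents that add atoms: osmium tetroxide (O=[Os](=O)(=O)=O), N-methylmorpholine N-oxide (C[N+]1([O-])CCOCC1), water (O)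
Why: Upjohn dihydroxylation, in which OsO4 reacts with the electron-rich trisubstituted ring alkene much faster than with the two conjugated esters and adds both oxygens suprafacially, expected from the α face because the β face of C8=C9 is screened by the axial angular methyl (as in 5α-steroid 2-enes), which sets C8 and C9.

**Compound list**

1 | prop-2-yn-1-ol (propargyl alcohol) | C#CCO | starting material
2 | (Z)-3-iodo-2-methylprop-2-en-1-ol (iodine cis to CH2OH) | OC/C(C)=C\I | intermediate
3 | propyne | CC#C | starting material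
4 | (Z)-2-methylhex-2-en-4-yn-1-ol | OC/C(C)=C\C#CC | intermediate
5 | [(1R,2R)-1-methyl-2-(prop-1-yn-1-yl)cyclopropyl]methanol (CH2OH and propynyl cis) | OC[C@]1(C)C[C@@H]1C#CC | intermediate
6 | (1R,2R)-1-methyl-2-(prop-1-yn-1-yl)cyclopropane-1-carbaldehyde | O=C[C@]1(C)C[C@@H]1C#CC | intermediate
7 | 4,4,5,5-tetramethyl-2-[(E)-2-[(1S,2S)-1-methyl-2-(prop-1-yn-1-yl)cyclopropyl]ethenyl]-1,3,2-dioxaborolane | CC1(C)OB(/C=C/[C@]2(C)C[C@@H]2C#CC)OC1(C)C | intermediate
8 | ethene (ethylene) | C=C | starting material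
9 | carbon monoxide | [C-]#[O+] | starting material
10 | 3-methyl-2-[(1S,2S)-2-methyl-2-[(E)-2-(4,4,5,5-tetramethyl-1,3,2-dioxaborolan-2-yl)ethenyl]cyclopropyl]cyclopent-2-en-1-one (the two alkenyl groups cis on the cyclopropane) | CC1(C)OB(/C=C/[C@]2(C)C[C@@H]2C3=C(C)CCC3=O)OC1(C)C | intermediate (not isolated)
11 | (3aS,4S)-3a,6-dimethyl-4-(4,4,5,5-tetramethyl-1,3,2-dioxaborolan-2-yl)-3,3a,4,7-tetrahydroazulen-1(2H)-one (boron trans to the angular methyl) | O=C1CC[C@@]2(C)[C@@H](B3OC(C)(C)C(C)(C)O3)C=C(C)CC=C12 | intermediate (not isolated)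
12 | (3aR,4S)-4-hydroxy-3a,6-dimethyl-3,3a,4,7-tetrahydroazulen-1(2H)-one (10α-hydroxy, C5=C6 and C8=C9 alkenes, C4 ketone) | O=C1CC[C@@]2(C)[C@@H](O)C=C(C)CC=C12 | intermediate
13 | (3aR,4S,8R,8aS)-4-hydroxy-3a,6-dimethyl-8-(4,4,5,5-tetramethyl-1,3,2-dioxaborolan-2-yl)-3,3a,4,7,8,8a-hexahydroazulen-1(2H)-one | CC1(C)OB([C@@H]2CC(C)=C[C@H](O)[C@]3(C)CCC(=O)[C@@H]23)OC1(C)C | intermediate (not isolated)
14 | (3aR,4S,8R,8aR)-4,8-dihydroxy-3a,6-dimethyl-3,3a,4,7,8,8a-hexahydroazulen-1(2H)-one (6α,10α-diol, trans ring fusion) | O[C@@H]1CC(C)=C[C@H](O)[C@]2(C)CCC(=O)[C@@H]12 | intermediate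
15 | (1S,3aR,4S,8R,8aR)-3a,6-dimethyl-1-(propan-2-yl)-1,2,3,3a,4,7,8,8a-octahydroazulene-1,4,8-triol (dauc-8-ene-4β,6α,10α-triol) | O[C@@H]1CC(C)=C[C@H](O)[C@]2(C)CC[C@](O)(C(C)C)[C@@H]12 | intermediate
16 | (Z)-2-methylbut-2-enoic acid (angelic acid) | C/C=C(/C)C(=O)O | starting material
17 | (1S,3aR,4S,8R,8aR)-1-hydroxy-3a,6-dimethyl-1-(propan-2-yl)-1,2,3,3a,4,7,8,8a-octahydroazulene-4,8-diyl bis[(Z)-2-methylbut-2-enoate] | C/C=C(/C)C(=O)O[C@@H]1CC(C)=C[C@H](OC(=O)/C(C)=C\C)[C@]2(C)CC[C@](O)(C(C)C)[C@@H]12 | intermediate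
18 | (1S,3aR,4R,5R,6S,8R,8aR)-1,5,6-trihydroxy-3a,6-dimethyl-1-(propan-2-yl)decahydroazulene-4,8-diyl bis[(Z)-2-methylbut-2-enoate] | C/C=C(/C)C(=O)O[C@@H]1C[C@](C)(O)[C@H](O)[C@H](OC(=O)/C(C)=C\C)[C@]2(C)CC[C@](O)(C(C)C)[C@@H]12 | target

**Step count and risks**

Total steps: 10. Longest linear sequence: 10 (from 1; compounds 3, 8, 9 and 16 are bought).

The three steps most likely to fail:

Step 6. The alkenylboronate or the strained 1-alkynyl-2-alkenylcyclopropane may not survive the cobalt chemistry, and the one-pot sequence is untested. The fallback sets out from 5 and builds the two rings in separate operations, with boron introduced last. Pauson–Khand reaction of 5 alone (Co2(CO)8, 1.1 equiv, then ethene 25 bar, DMSO, toluene, 80 °C) gives 2-[(1S,2R)-2-(hydroxymethyl)-2-methylcyclopropyl]-3-methylcyclopent-2-en-1-one F1. Oxidation with nPr4N[RuO4]/NMO gives (1R,2S)-1-methyl-2-(2-methyl-5-oxocyclopent-1-en-1-yl)cyclopropane-1-carbaldehyde F2. Aldehyde-selective boron–Wittig olefination as in step 5 (−78 °C) comes back to the route at 10, which is then heated on its own (toluene, 140 °C) to 11 and oxidised to 12.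

Step 7. The face of boron delivery at C6 and the configuration at C5 rest on substrate bias alone. The fallback sets out from 12: nucleophilic epoxidation (t-BuOOH, DBU, CH2Cl2) gives the 5α,6α-epoxy-10α-hydroxy ketone F3. Reductive cleavage of its Cα–O bond with Na[PhSeB(OEt)3] (from (PhSe)2 and NaBH4, EtOH, AcOH) then comes back to the route at 14, the C5 proton again being set by equilibration.

Step 10. The α-face preference is uncertain, because the pseudo-axial 10α-ester also shields the α face and OsO4 usually adds anti to an allylic ester. The fallback sets out from 15 and fixes every centre mechanistically.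
- Hydroxyl-directed epoxidation (VO(acac)2, t-BuOOH, CH2Cl2), syn to the axial 10α-hydroxyl, gives the 8α,9α-epoxy-4β,6α,10α-triol F4.
- Acylation as in step 9 gives the 8α,9α-epoxy-6α,10α-bis-angelate F5.
- Anti opening at the secondary carbon with Li2NiBr4 (THF, 0 °C) gives the 9β-bromo-8α-hydroxy-6α,10α-bis-angelate F6.
- AgOTf in wet acetone, buffered with 2,6-di-tert-butylpyridine, ionises the bromide with participation of the trans-diaxial 10α-angelate. Hydrolysis of the resulting dioxolanylium ion (ester kept on the axial oxygen) comes back to the route at 18.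

Further compounds
F1 | step 6 | 2-[(1S,2R)-2-(hydroxymethyl)-2-methylcyclopropyl]-3-methylcyclopent-2-en-1-one | OC[C@]1(C)C[C@@H]1C2=C(C)CCC2=O
F2 | step 6 | (1R,2S)-1-methyl-2-(2-methyl-5-oxocyclopent-1-en-1-yl)cyclopropane-1-carbaldehyde | O=C[C@]1(C)C[C@@H]1C2=C(C)CCC2=O
F3 | step 7 | 5α,6α-epoxy-10α-hydroxy ketone (oxirane across C5–C6 of 12, oxygen opposite the angular methyl) | O1[C@@H]2CC(C)=C[C@H](O)[C@]3(C)CCC(=O)[C@@]123
F4 | step 10 | 8α,9α-epoxy-4β,6α,10α-triol (oxirane across C8–C9 of 15) | O[C@@H]1C[C@]2(C)O[C@@H]2[C@H](O)[C@]3(C)CC[C@](O)(C(C)C)[C@@H]13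
F5 | step 10 | 8α,9α-epoxy-6α,10α-bis-angelate (bis[(Z)-2-methylbut-2-enoate] of F4) | C/C=C(/C)C(=O)O[C@@H]1C[C@]2(C)O[C@@H]2[C@H](OC(=O)/C(C)=C\C)[C@]3(C)CC[C@](O)(C(C)C)[C@@H]13
F6 | step 10 | 9β-bromo-8α-hydroxy-6α,10α-bis-angelate | C/C=C(/C)C(=O)O[C@@H]1C[C@](C)(O)[C@@H](Br)[C@H](OC(=O)/C(C)=C\C)[C@]2(C)CC[C@](O)(C(C)C)[C@@H]12
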